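**Target:** CNP0154031.0 = 2-hentriacontyl-5,7-dihydroxy-8-methyl-4H-chromen-4-one (14). The route is five steps; ring A is built by a cyclobutenone–alkoxyalkyne benzannulation that fixes the methyl position by construction.

## The problem

- Target 14 is a pyran-4-one ring fused through C4a–C8a to a benzene ring (ring A), with an unbranched C31 chain on C2 and no stereocentre. Every selectivity question is therefore one of position.
- Ring A is a phloroglucinol core with five of six carbons substituted: oxygen on C5, C7 and C8a (the ring oxygen O1), a C-methyl on C8 between O1 and the C7 hydroxyl, the C4 carbonyl on C4a, and hydrogen only on C6.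
- The hard part is to place the methyl on C8 and not on C6. An acylated C-methylphloroglucinol has two hydroxyls ortho to the acyl group, and pyranone closure can use either. A 5-hydroxychromone can also pass between the 6-methyl and 8-methyl series by ring opening and reclosure in hot protic acid (Wessely–Moser rearrangement).
- The oxygen that becomes O1 must therefore be told apart from the C5 oxygen before the pyranone is closed, and the C5 oxygen should stay masked until the end.
- The chain is the second issue. No C31 building block is sold; the nearest are C32 and C30 wax lipids. Every chain-bearing intermediate is a wax of low solubility in cold or polar media, so the chain should enter late.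
- The free phloroglucinol ring is easily oxidised and C-alkylated. This argues for ether protection of both phenols and one aprotic deprotection as the last step.
- The feature that opens a different plan: in ring A the atoms O1–C8a, C8–CH3 and C7–O form an oxygen/alkyl/oxygen triad, the third oxygen (on C5) is para to C8, and C6 and C4a are CH positions. This is exactly the pattern formed when a 3-alkoxy vinylketene (carbons C8a, C4a, C5, C6) takes up a 1-alkoxyalkyne (carbons C8, C7). The ketene oxygen ends as the only free hydroxyl, on C8a next to the methyl.

## Retrosynthesis

**14 ⇒ 13.** The two O–CH2CH3 bonds on the C5 and C7 oxygens are cut. Ethyl ethers are chosen because they are what the ring-forming step delivers; no protecting-group step is added. The forward reaction must cleave both ethers without opening the pyranone, since a ring-opened 5-hydroxy compound could reclose to the 6-methyl isomer. This calls for a Lewis acid under aprotic, cold conditions.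

**13 ⇒ 12 ⇒ 11 ⇒ 9 + 10.** The pyranone is cut at O1–C2 (cyclodehydration of diketone 12) and at C2–C3 (acyl transfer within ester 11).
- The carboxyl carbon of acid 10 becomes C2, so the whole chain comes from one purchasable C32 lipid.
- Tethering the acyl group to oxygen as ester 11 first makes the C–C bond formation intramolecular. This is needed for an enolisable aliphatic acyl group and a waxy partner.
- Ketone 9 has a single phenolic hydroxyl, the one beside the C-methyl. Closure of 12 can therefore only give the 8-methyl chromone.
- The precursors are a C13 ketone and a commodity-type fatty acid.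

**9 ⇒ 7.** The aryl–acetyl bond (C4a–C4) is cut. In phenol 7 only one position is ortho to the free hydroxyl, so an ortho-selective acetylation has only one site to find. The competing para position lies between the two ethoxy groups. A direct chromone annulation of 7 with a β-keto ester was set aside, because electron-rich phenols give coumarins in such condensations. The forward reaction needs ortho delivery, obtained through the boron chelate 8.

**7 ⇒ 1 + 2.** Ring A is taken apart at C8a–C8, C7–C6 and C8a–C4a (future chromone numbering).
- C8 with its methyl and C7 with its oxygen leave as alkyne 2.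
- C8a, C4a, C5 and C6 with the O1 and C5 oxygens leave as cyclobutenone 1.
- In the forward direction the two alkyne carbons are inserted into the C1–C2 bond of 1, by way of 3, 4, 5 and 6.
- This cut is preferred over any cut that keeps an intact phloroglucinol, because it creates the three oxygens in different states in one operation: one free OH and two ethers. The free OH is placed next to the methyl by the polarity of the reacting partners, not by a selective protection.
- The precursors are two C4–C5 liquids from the catalogue.

## Roads not taken

**Alternative 1:** the obvious route, cutting O1–C2 and C2–C3 on an acylphloroglucinol.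
- 2-Methylbenzene-1,3,5-triol A1 would be C-acetylated to 1-(2,4,6-trihydroxy-3-methylphenyl)ethan-1-one A2. A2 would be acylated with chain acid 10, rearranged (Baker–Venkataraman) and cyclodehydrated.
- In A2 both hydroxyls ortho to the acetyl group are free and hydrogen-bonded. Partial etherification cannot separate them cleanly, and closure can take either, so 14 would be accompanied by 2-hentriacontyl-5,7-dihydroxy-6-methyl-4H-chromen-4-one A3.
- Any acidic step with the 5-OH free also allows 14 and A3 to equilibrate. Two C41 waxes that differ only in the place of one methyl would be hard to separate.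
- The chosen plan never has two candidate oxygens; the distinction is made when ring A is built.

**Alternative 2:** cutting C8a–O1 on an aryl ketone that lacks this oxygen.
- 2,4-Dimethoxy-1-methylbenzene A4 would be acetylated to 1-(2,4-dimethoxy-5-methylphenyl)ethan-1-one A5. The key step would be a ketone-directed ortho C–H hydroxylation (Pd(OAc)2 with a strong oxidant in trifluoroacetic acid) to 1-(2-hydroxy-4,6-dimethoxy-3-methylphenyl)ethan-1-one A6, followed by the chemistry of steps 3 to 5.
- A5 has only one ortho C–H, so the regiochemistry would also be unambiguous. However, that C–H is flanked by acetyl and methyl, which hinders cyclometalation at divalent palladium.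
- A5 is an electron-rich dimethoxyarene that the oxidant can attack directly. Selectivity would then rest on the catalyst outrunning a background oxidation.
- The step forms one C–O bond at the same step count. The benzannulation sets four ring positions with no selectivity contest.

**Alternative 3:** an electrochemical chain union, cutting a CH2–CH2 bond inside the chain.
- 11-(5,7-Diethoxy-8-methyl-4-oxo-4H-chromen-2-yl)undecanoic acid A7 and an excess of docosanoic acid A8 would be coupled by mixed Kolbe electrolysis (platinum anode, partly neutralised methanol) to give 13.
- This would build the C31 chain from cheap C12 and C22 lipids by joining two carbons of like polarity. But the mixed coupling is statistical: both symmetrical dimers form and much of A7 is lost.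
- The dialkoxychromone ring can be oxidised at the anode potential of a Kolbe reaction.
- A7 still needs ketone 9 and several more steps, so the ring-A problem is not touched. Since acid 10 is sold with the full chain, the electrolysis would solve the lesser problem at higher cost.

Key step: step 1

Assumption: the side chain of the SMILES is read as unbranched hentriacontyl (31 carbons, C41H70O4); 1, 2 and 10 (lacceroic acid) are taken as catalogue chemicals.

## Route

Step 1
Reactants: 1 3-ethoxycyclobut-2-en-1-one; 2 1-ethoxyprop-1-yne
Product: 7 3,5-diethoxy-2-methylphenol, via vinylketene 3 (not isolated), via vinylcyclobutenone 4 (not isolated), via dienylketene 5 (not isolated), via cyclohexadienone 6 (not isolated)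
Conditions: 2 (1.5 equiv), toluene, 85 °C, sealed tube
Reagents that add atoms: none
Why: Danheiser benzannulation: heating should open 1 by 4π-electrocyclic ring opening to the ethoxy-substituted vinylketene 3. The ketene C=C of 3 then adds to 2 in a [2+2] cycloaddition that closes the four-membered ring of 4, the electrophilic ketene carbonyl carbon bonding to the nucleophilic methyl-bearing carbon of the ynol ether and the ketene α-carbon to the ethoxy-bearing carbon. Reversible 4π-opening of 4 gives dienylketene 5, whose thermal disrotatory 6π-electrocyclization closes the six-membered carbocycle as dienone 6, and enolisation to phenol 7 is driven by aromatisation. In sum the two alkyne carbons are inserted into the C1–C2 bond of 1, so the carbonyl oxygen of 1 becomes the free OH beside the methyl carbon, the ethoxy group of 2 lies on the other side of the methyl and the ethoxy group of 1 para to it. The closest known reaction type is the benzannulation of 3-alkyl- and 3-arylcyclobutenones with alkoxy- and silyloxyalkynes to resorcinol monoethers, which passes through 3-alkoxy-4-alkenylcyclobutenones of the same kind as 4; the only new element is the ethoxy group on the cyclobutenone. No stereocentre is created in the product, and the one in 4 is erased on ring opening. The selectivity needed is the orientation of the [2+2] step, secured by the matched polarisation of ketene and ynol ether; a [4+2] union of 3 across its carbonyl carbon and C4 would lead to the same dienone 6.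

Step 2
Reactants: 7 3,5-diethoxy-2-methylphenol
Product: 9 1-(4,6-diethoxy-2-hydroxy-3-methylphenyl)ethan-1-one, via difluoroboron chelate 8 (not isolated)
Conditions: AcOH, BF3·OEt2 (3 equiv), 90 °C; then EtOH/H2O, reflux
Reagents that add atoms: acetic acid, CC(=O)O
Why: Friedel–Crafts/Fries-type ortho-acetylation of a phenol; the only carbon ortho to the hydroxyl is C6, and the ortho product is drained as the six-membered O–BF2–O chelate 8, which should favour it over the para position between the two ethoxy groups. Hydrolysis of 8 should give 9; aryl ethyl ethers are inert to BF3 under these conditions.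

Step 3
Reactants: 9 1-(4,6-diethoxy-2-hydroxy-3-methylphenyl)ethan-1-one; 10 dotriacontanoic acid
Product: 11 2-acetyl-3,5-diethoxy-6-methylphenyl dotriacontanoate
Conditions: DCC (1.3 equiv), DMAP (0.3 equiv), CH2Cl2/THF, 40 °C
Reagents that add atoms: none
Why: Steglich esterification; the acylpyridinium ion formed with DMAP should acylate the hydrogen-bonded, flanked phenol, and the warm solvent mixture keeps the C32 acid in solution.

Step 4
Reactants: 11 2-acetyl-3,5-diethoxy-6-methylphenyl dotriacontanoate
Product: 13 5,7-diethoxy-2-hentriacontyl-8-methyl-4H-chromen-4-one, via diketone 12 (not isolated)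
Conditions: LiN(SiMe3)2 (2.5 equiv), THF, 0 °C → 40 °C; aq. HCl; then p-TsOH·H2O (0.2 equiv), toluene, reflux, Dean–Stark
Reagents that add atoms: none
Why: Baker–Venkataraman rearrangement (the acetyl enolate attacks the neighbouring aryl ester through a six-membered transition state, O→C acyl shift) to diketone 12, then acid-catalysed cyclodehydration of the 2-hydroxyaryl 1,3-diketone. Diketone 12 has one phenolic OH only, the one next to the C-methyl, so only the 8-methyl chromone can form; the ethers are stable to both stages.

Step 5
Reactants: 13 5,7-diethoxy-2-hentriacontyl-8-methyl-4H-chromen-4-one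
Product: 14 2-hentriacontyl-5,7-dihydroxy-8-methyl-4H-chromen-4-one
Conditions: BBr3 (6 equiv), CH2Cl2, −78 °C → rt; then H2O
Reagents that add atoms: none
Why: Lewis-acid cleavage of both aryl ethyl ethers (bromide attacks the O-ethyl carbon of the boron-bound ether; the C5 ether is assisted by chelation to the C4 carbonyl). The aprotic, cold conditions should leave the pyranone closed, so no shift to the 6-methyl series is expected, and the saturated chain is inert.

## Compound list

1 | 3-ethoxycyclobut-2-en-1-one | CCOC1=CC(=O)C1 | starting material
2 | 1-ethoxyprop-1-yne | CC#COCC | starting material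
3 | 3-ethoxybuta-1,3-dien-1-one (vinylketene) | C=C(OCC)C=C=O | intermediate
4 | 3-ethoxy-4-(1-ethoxyethenyl)-2-methylcyclobut-2-en-1-one (racemic) | CCOC(=C)C1C(=O)C(C)=C1OCC | intermediate
5 | (3E)-3,5-diethoxy-2-methylhexa-1,3,5-trien-1-one (dienylketene) | O=C=C(C)/C(OCC)=C\C(=C)OCC | intermediate
6 | 3,5-diethoxy-2-methylcyclohexa-2,4-dien-1-one | CCOC1=CC(OCC)=C(C)C(=O)C1 | intermediate
7 | 3,5-diethoxy-2-methylphenol | CCOc1cc(O)c(C)c(OCC)c1 | intermediate
8 | 5,7-diethoxy-2,2-difluoro-4,8-dimethyl-1,3,2-benzodioxaborinine (difluoroboron chelate of 9) | CCOc1cc(OCC)c2c(c1C)O[B-](F)(F)[O+]=C2C | intermediate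
9 | 1-(4,6-diethoxy-2-hydroxy-3-methylphenyl)ethan-1-one | CC(=O)c1c(O)c(C)c(OCC)cc1OCC | intermediate
10 | dotriacontanoic acid | CCCCCCCCCCCCCCCCCCCCCCCCCCCCCCCC(=O)O | starting material
11 | 2-acetyl-3,5-diethoxy-6-methylphenyl dotriacontanoate | CCCCCCCCCCCCCCCCCCCCCCCCCCCCCCCC(=O)Oc1c(C)c(OCC)cc(OCC)c1C(C)=O | intermediate
12 | 1-(4,6-diethoxy-2-hydroxy-3-methylphenyl)tetratriacontane-1,3-dione | CCCCCCCCCCCCCCCCCCCCCCCCCCCCCCCC(=O)CC(=O)c1c(O)c(C)c(OCC)cc1OCC | intermediate
13 | 5,7-diethoxy-2-hentriacontyl-8-methyl-4H-chromen-4-one | CCCCCCCCCCCCCCCCCCCCCCCCCCCCCCCc1cc(=O)c2c(OCC)cc(OCC)c(C)c2o1 | intermediate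
14 | 2-hentriacontyl-5,7-dihydroxy-8-methyl-4H-chromen-4-one | CCCCCCCCCCCCCCCCCCCCCCCCCCCCCCCc1cc(=O)c2c(O)cc(O)c(C)c2o1 | target

## Step count and least certain steps

Total step count: 5. Longest linear sequence: 5 steps (1 + 2 → 7 → 9 → 11 → 13 → 14).

**Step 1 (key step).**
- What may go wrong: the electrocyclic opening of 1, a vinylogous ester, may be slower than that of alkyl-substituted cyclobutenones. It may need temperatures at which 2 loses ethylene by retro-ene fragmentation.
- The phenol formed can also be O-acylated by 3, and 3 can oligomerise. Such esters would be returned to 7 by brief K2CO3/MeOH treatment of the crude product.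
- Fallback: the ketene is made by a polar elimination from a different building block, not by the pericyclic opening. It sets out from 2.
- (E)-3-Ethoxybut-2-enoic acid F1 is obtained by saponification of commercial ethyl (E)-3-ethoxybut-2-enoate (KOH, aqueous EtOH). Oxalyl chloride and catalytic DMF convert it into (E)-3-ethoxybut-2-enoyl chloride F2.
- Slow addition of NEt3 to F2 and 2 in CH2Cl2 at 0 °C should generate 3 by 1,4-dehydrochlorination, at a temperature where 2 is stable, and [2+2] capture should give 4.
- After a change of solvent to toluene, heating to 80 °C should complete 4 → 5 → 6 → 7, where the fallback rejoins the route.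
- Each stage is of a known type: vinylketenes from β-substituted crotonyl chlorides, ketene–alkoxyalkyne cycloaddition, and thermolysis of 4-alkenyl-3-alkoxycyclobutenones to phenols.

**Step 2.**
- What may go wrong: acylation at C4 of 7 (para to the hydroxyl, between the two ethoxy groups) in competition with C6, since both positions are doubly activated; or O-acetylation without migration to carbon.
- Fallback: directed metalation in place of electrophilic substitution. It sets out from 7.
- MOMCl and iPr2NEt should give 1,5-diethoxy-3-(methoxymethoxy)-2-methylbenzene F3.
- n-BuLi/TMEDA in THF at 0 °C should lithiate the ring position between the chelating acetal ether and its ethoxy neighbour. N-Methoxy-N-methylacetamide then gives 1-[4,6-diethoxy-2-(methoxymethoxy)-3-methylphenyl]ethan-1-one F4.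
- HCl in MeOH removes the acetal and returns to the route at 9.

**Step 4.**
- What may go wrong: deprotonation of 11 at the ester α-carbon instead of the acetyl group, followed by loss of the chain as a ketene (E1cB), or intermolecular acyl transfer. Either returns 9. Low solubility of the wax ester in cold THF would aggravate this.
- Fallback: the chain is joined by C-alkylation in place of acyl transfer. It sets out from 9 and also bypasses step 3.
- Claisen condensation with ethyl acetate (NaH, EtOAc/THF, reflux) should give 1-(4,6-diethoxy-2-hydroxy-3-methylphenyl)butane-1,3-dione F5.
- Cyclodehydration (p-TsOH, toluene, reflux) should give 5,7-diethoxy-2,8-dimethyl-4H-chromen-4-one F6.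
- LiN(iPr)2 in THF at −78 °C deprotonates the C2 methyl group (vinylogous enolate); the C8 methyl is an ordinary aryl methyl and is not touched. Alkylation with commercial 1-bromotriacontane (NaI, warming to rt) returns to the route at 13.

## Further compounds

F1 | step 1 | (E)-3-ethoxybut-2-enoic acid | CCO/C(C)=C/C(=O)O
F2 | step 1 | (E)-3-ethoxybut-2-enoyl chloride | CCO/C(C)=C/C(=O)Cl
F3 | step 2 | 1,5-diethoxy-3-(methoxymethoxy)-2-methylbenzene | CCOc1cc(OCOC)c(C)c(OCC)c1
F4 | step 2 | 1-[4,6-diethoxy-2-(methoxymethoxy)-3-methylphenyl]ethan-1-one | CC(=O)c1c(OCOC)c(C)c(OCC)cc1OCC
F5 | step 4 | 1-(4,6-diethoxy-2-hydroxy-3-methylphenyl)butane-1,3-dione | CC(=O)CC(=O)c1c(O)c(C)c(OCC)cc1OCC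
F6 | step 4 | 5,7-diethoxy-2,8-dimethyl-4H-chromen-4-one | Cc1cc(=O)c2c(OCC)cc(OCC)c(C)c2o1
A1 | alternative 1 | 2-methylbenzene-1,3,5-triol | Cc1c(O)cc(O)cc1O
A2 | alternative 1 | 1-(2,4,6-trihydroxy-3-methylphenyl)ethan-1-one | CC(=O)c1c(O)cc(O)c(C)c1O
A3 | alternative 1 | 2-hentriacontyl-5,7-dihydroxy-6-methyl-4H-chromen-4-one | CCCCCCCCCCCCCCCCCCCCCCCCCCCCCCCc1cc(=O)c2c(O)c(C)c(O)cc2o1
A4 | alternative 2 | 2,4-dimethoxy-1-methylbenzene | Cc1ccc(OC)cc1OC
A5 | alternative 2 | 1-(2,4-dimethoxy-5-methylphenyl)ethan-1-one | CC(=O)c1cc(C)c(OC)cc1OC
A6 | alternative 2 | 1-(2-hydroxy-4,6-dimethoxy-3-methylphenyl)ethan-1-one | CC(=O)c1c(O)c(C)c(OC)cc1OC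
A7 | alternative 3 | 11-(5,7-diethoxy-8-methyl-4-oxo-4H-chromen-2-yl)undecanoic acid | OC(=O)CCCCCCCCCCc1cc(=O)c2c(OCC)cc(OCC)c(C)c2o1
A8 | alternative 3 | docosanoic acid | CCCCCCCCCCCCCCCCCCCCCC(=O)O
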